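Ring A, fully substituted, is assembled from a four-carbon and a two-carbon unit, which avoids differentiating a phloroglucinol. Heating a racemic 3-benzyloxy-4-prenylcyclobutenone (itself from a ketene–ynol ether cycloaddition) with methoxy(trimethylsilyl)ethyne forms C8–C8a, C6–C7 and C4a–C8a in one operation. The step exploits the meta-trioxygenated, hexasubstituted pattern of ring A. The ketene carbonyl emerges as the only free hydroxyl (on C8a, the future pyran O1). O5 arrives benzylated and O7 methylated, and the prenyl chain sits on C4a. Silicon flags C8, the crowded carbon between O7 and O1 that must finally carry the cinnamoyl group.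

Key step: step 4

Assumption: 5-methylhex-4-enoic acid, (E)-4-(benzyloxy)cinnamic acid and the L-series Shi ketone (otherwise made from L-sorbose) are treated as catalogue chemicals; atom labels O1 to C8a follow the chroman numbering of the target.

Step 1
Reactants: 1 chloroacetaldehyde dimethyl acetal
Product: 3 1-methoxy-2-(trimethylsilyl)ethyne, via lithium methoxyacetylide 2 (not isolated)
Conditions: Et2NH, n-BuLi (3.1 equiv each), THF, 0 °C; 1, 0 °C to rt; TMSCl (2.2 equiv), −78 °C to rt; distillation
Reagents that add atoms: chlorotrimethylsilane, C[Si](C)(C)Cl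
Why: Base-induced double elimination (loss of MeOH and HCl) followed by deprotonation is the standard entry to lithium alkoxyacetylides, and adding TMSCl at −78 °C lets the anions be silylated ahead of the free amine (acetylide C-silylation).

Step 2
Reactants: 4 benzyl alcohol; 5 trichloroethylene
Product: 8 (benzyloxy)ethyne, via benzyl (E)-1,2-dichlorovinyl ether 6 (not isolated), via lithium (benzyloxy)acetylide 7 (not isolated)
Conditions: KH (1.2 equiv), THF, 0 °C; 5, −50 °C to rt; n-BuLi (2.4 equiv), −78 to −40 °C; H2O, −78 °C; cold pentane extraction, used at once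
Reagents that add atoms: none
Why: This is the trichloroethylene route to ynol ethers: potassium benzyloxide adds anti to dichloroacetylene formed in situ to give 6, n-BuLi effects elimination and chlorine–lithium exchange to 7, and protonation gives 8, which is handled cold because benzyl alkynyl ethers rearrange sigmatropically on warming.

Step 3
Reactants: 9 5-methylhex-4-enoic acid; 8 (benzyloxy)ethyne
Product: 12 3-(benzyloxy)-4-(3-methylbut-2-en-1-yl)cyclobut-2-en-1-one (racemic), via 5-methylhex-4-enoyl chloride 10 (not isolated), via prenylketene 11 (not isolated)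
Conditions: 9, (COCl)2, DMF (cat.), CH2Cl2, 0 °C to rt, evaporate; slow addition of 10 to 8, Et3N, Et2O, 0 °C to rt
Reagents that add atoms: none
Why: In this ketene–ynol ether [2+2] cycloaddition, dehydrochlorination of 10 gives monoalkylketene 11, whose carbonyl carbon is attacked by the unsubstituted nucleophilic terminus of 8, so oxygen ends on C3 and prenyl on C4 without deprotonating a cyclobutenone at C4 (an antiaromatic cyclobutadienolate), and the one-carbon tether rules out intramolecular ketene–alkene addition.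

Step 4
Reactants: 12 3-(benzyloxy)-4-(3-methylbut-2-en-1-yl)cyclobut-2-en-1-one; 3 1-methoxy-2-(trimethylsilyl)ethyne
Product: 17 3-(benzyloxy)-5-methoxy-2-(3-methylbut-2-en-1-yl)-6-(trimethylsilyl)phenol, via vinylketene 13 (not isolated), via alkenylcyclobutenone 14 (not isolated), via dienylketene 15 (not isolated), via cyclohexadienone 16 (not isolated)
Conditions: 3 (1.5 equiv), toluene (degassed, base-washed sealed tube), 80 °C then 110 °C
Reagents that add atoms: none
Why: Conrotatory four-electron opening of strained 12, with the C4 prenyl group turning outward, releases vinylketene 13, whose C=C=O unit adds 3 in a [2+2] sense to give 14; a second four-electron opening to dienylketene 15, six-electron closure to dienone 16 and enolisation deliver phenol 17. The closest known reaction type is the Danheiser benzannulation of cyclobutenones with alkoxyalkynes, of which a C-silylated ynol ether is only a bulkier member. Ring A is closed by the disrotatory 6π electrocyclisation of 15 (C4a–C8a), after C8–C8a and C6–C7 have been made in the cycloaddition. No stereocentre is formed, and the racemic C4 centre of 12 vanishes on aromatisation. The selectivity needed is the orientation of the ketene–alkyne union: donation from the methoxy oxygen makes the silicon-bearing alkyne carbon the nucleophile, so it bonds to the electrophilic ketene carbonyl carbon and silicon lands on C8 with methoxy on C7. The medium is kept neutral and aprotic because 17 is an acid-labile arylsilane, and the methyl ynol ether has no β-hydrogen through which it could fragment on heating.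

Step 5
Reactants: 17 3-(benzyloxy)-5-methoxy-2-(3-methylbut-2-en-1-yl)-6-(trimethylsilyl)phenol
Product: 18 [3-(benzyloxy)-5-methoxy-2-(3-methylbut-2-en-1-yl)-6-(trimethylsilyl)phenoxy](tert-butyl)dimethylsilane
Conditions: TBSOTf, 2,6-lutidine, CH2Cl2, 0 °C
Reagents that add atoms: tert-butyldimethylsilyl triflate, CC(C)(C)[Si](C)(C)OS(=O)(=O)C(F)(F)F
Why: Silyl ether formation masks the lone phenol, which would otherwise be oxidised in step 6 and, as its phenoxide in that alkaline medium, would open the new epoxide in the 5-exo mode to the wrong (dihydrobenzofuran) ring.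

Step 6
Reactants: 18 [3-(benzyloxy)-5-methoxy-2-(3-methylbut-2-en-1-yl)-6-(trimethylsilyl)phenoxy](tert-butyl)dimethylsilane
Product: 19 [3-(benzyloxy)-2-{[(2S)-3,3-dimethyloxiran-2-yl]methyl}-5-methoxy-6-(trimethylsilyl)phenoxy](tert-butyl)dimethylsilane
Conditions: 1,2:4,5-di-O-isopropylidene-β-L-erythro-2,3-hexodiulo-2,6-pyranose (L-series Shi ketone, 30 mol %), Oxone (2KHSO5·KHSO4·K2SO4), K2CO3, Bu4NHSO4, MeCN–CH2(OMe)2, aq. Na2B4O7/Na2EDTA buffer (pH 10.5), 0 °C
Reagents that add atoms: potassium peroxymonosulfate (active part of Oxone), [K+].[O-]S(=O)(=O)OO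
Why: In the Shi asymmetric epoxidation the chiral dioxirane attacks the only nucleophilic alkene through a spiro transition state; the D-fructose ketone turns RCH2CH=CMe2 into (R)-epoxides, so the L-series ketone should give the (S)-epoxide, whose C–O bond becomes the C3–OH bond of the target.

Step 7
Reactants: 19 [3-(benzyloxy)-2-{[(2S)-3,3-dimethyloxiran-2-yl]methyl}-5-methoxy-6-(trimethylsilyl)phenoxy](tert-butyl)dimethylsilane
Product: 20 [3-(benzyloxy)-2-{[(2S)-3,3-dimethyloxiran-2-yl]methyl}-6-iodo-5-methoxyphenoxy](tert-butyl)dimethylsilane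
Conditions: NIS (1.0 equiv), NaHCO3 (solid), MeCN, 0 °C, dark
Reagents that add atoms: N-iodosuccinimide, O=C1CCC(=O)N1I
Why: Electrophilic ipso-iododesilylation is favoured at C8 by β-silicon stabilisation of the σ-complex and by relief of strain, neutral NIS spares the epoxide, and the exchange precedes the first acidic operation because a trioxygenated arylsilane is expected to protodesilylate about as readily as the epoxide opens.

Step 8
Reactants: 20 [3-(benzyloxy)-2-{[(2S)-3,3-dimethyloxiran-2-yl]methyl}-6-iodo-5-methoxyphenoxy](tert-butyl)dimethylsilane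
Product: 22 (3S)-5-(benzyloxy)-8-iodo-7-methoxy-2,2-dimethylchroman-3-ol, via epoxy phenol 21 (not isolated)
Conditions: TBAF (1.1 equiv), AcOH (1.5 equiv), THF, 0 °C; extractive work-up; CSA (10 mol %), CH2Cl2, −20 to 0 °C
Reagents that add atoms: none
Why: Buffered fluoride frees the phenol in neutral form (no phenoxide, hence no 5-exo attack), and Brønsted acid then directs the acid-catalysed 6-endo epoxide opening to the tertiary carbon that best carries positive charge, so O1–C2 forms, the C3–O bond is untouched and (S) is retained, while benzylated O5 cannot compete.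

Step 9
Reactants: 23 (E)-3-[4-(benzyloxy)phenyl]prop-2-enoic acid
Product: 25 (E)-3-[4-(benzyloxy)phenyl]-N-methoxy-N-methylprop-2-enamide, via acyl imidazole 24 (not isolated)
Conditions: CDI, THF, rt; MeNHOMe·HCl, rt
Reagents that add atoms: N,O-dimethylhydroxylamine hydrochloride, CNOC.Cl
Why: Amide formation through the acyl imidazole (CDI activation) leaves the E-alkene and the benzyl ether untouched.

Step 10
Reactants: 22 (3S)-5-(benzyloxy)-8-iodo-7-methoxy-2,2-dimethylchroman-3-ol; 25 (E)-3-[4-(benzyloxy)phenyl]-N-methoxy-N-methylprop-2-enamide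
Product: 28 (E)-1-[(3S)-5-(benzyloxy)-3-hydroxy-7-methoxy-2,2-dimethylchroman-8-yl]-3-[4-(benzyloxy)phenyl]prop-2-en-1-one, via sodium alkoxide 26 (not isolated), via aryllithium 27 (not isolated)
Conditions: 22, NaH (1.1 equiv), THF, 0 °C; n-BuLi (1.1 equiv), −78 °C; 25 (1.3 equiv), −78 to 0 °C; aq. NH4Cl
Reagents that add atoms: none
Why: In this Weinreb ketone synthesis the alcohol is first turned into its sodium alkoxide so that no proton can quench the carbanion, iodine–lithium exchange gives the 2,6-dialkoxyaryllithium 27, and its 1,2-addition to 25 stops at the ketone stage until work-up, which places the E-enone on hindered C8 and leaves C3 untouched.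

Step 11
Reactants: 28 (E)-1-[(3S)-5-(benzyloxy)-3-hydroxy-7-methoxy-2,2-dimethylchroman-8-yl]-3-[4-(benzyloxy)phenyl]prop-2-en-1-one
Product: 29 (E)-1-[(3S)-3,5-dihydroxy-7-methoxy-2,2-dimethylchroman-8-yl]-3-(4-hydroxyphenyl)prop-2-en-1-one
Conditions: BCl3 (5 equiv), C6HMe5 (6 equiv), CH2Cl2, −78 °C; MeOH then H2O quench at −78 °C
Reagents that add atoms: none
Why: In this Lewis-acid debenzylation with a non-basic cation scavenger, BCl3 at −78 °C ionises both benzyl aryl ethers and pentamethylbenzene traps the benzyl cation, which spares the enone, while cleavage of the methyl ether beside the ketone normally needs a higher temperature and the C3 borate is hydrolysed on work-up.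

Compound list
1 | chloroacetaldehyde dimethyl acetal | COC(CCl)OC | starting material
2 | lithium methoxyacetylide | [Li]C#COC | intermediate
3 | 1-methoxy-2-(trimethylsilyl)ethyne | COC#C[Si](C)(C)C | intermediate
4 | benzyl alcohol | OCc1ccccc1 | starting material
5 | trichloroethylene | ClC=C(Cl)Cl | starting material
6 | benzyl (E)-1,2-dichlorovinyl ether | Cl/C=C(/Cl)OCc1ccccc1 | intermediate
7 | lithium (benzyloxy)acetylide | [Li]C#COCc1ccccc1 | intermediate
8 | (benzyloxy)ethyne | C#COCc1ccccc1 | intermediate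
9 | 5-methylhex-4-enoic acid | CC(C)=CCCC(=O)O | starting material
10 | 5-methylhex-4-enoyl chloride | CC(C)=CCCC(=O)Cl | intermediate
11 | prenylketene (5-methylhexa-1,4-dien-1-one) | CC(C)=CCC=C=O | intermediate
12 | 3-(benzyloxy)-4-(3-methylbut-2-en-1-yl)cyclobut-2-en-1-one (racemic) | O=C1C=C(OCc2ccccc2)C1CC=C(C)C | intermediate
13 | (3Z)-3-(benzyloxy)-7-methylocta-1,3,6-trien-1-one (vinylketene, prenyl CH2 trans to C2) | O=C=C/C(OCc1ccccc1)=C/CC=C(C)C | intermediate
14 | 4-[(1Z)-1-(benzyloxy)-5-methylhexa-1,4-dien-1-yl]-3-methoxy-2-(trimethylsilyl)cyclobut-2-en-1-one (racemic) | O=C1C([Si](C)(C)C)=C(OC)C1/C(OCc2ccccc2)=C/CC=C(C)C | intermediate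
15 | (3E,5Z)-5-(benzyloxy)-3-methoxy-9-methyl-2-(trimethylsilyl)deca-1,3,5,8-tetraen-1-one (dienylketene, C2 and C5 cis) | O=C=C([Si](C)(C)C)/C(OC)=C\C(OCc1ccccc1)=C\CC=C(C)C | intermediate
16 | 5-(benzyloxy)-3-methoxy-6-(3-methylbut-2-en-1-yl)-2-(trimethylsilyl)cyclohexa-2,4-dien-1-one (racemic) | O=C1C([Si](C)(C)C)=C(OC)C=C(OCc2ccccc2)C1CC=C(C)C | intermediate
17 | 3-(benzyloxy)-5-methoxy-2-(3-methylbut-2-en-1-yl)-6-(trimethylsilyl)phenol | COc1cc(OCc2ccccc2)c(CC=C(C)C)c(O)c1[Si](C)(C)C | intermediate
18 | [3-(benzyloxy)-5-methoxy-2-(3-methylbut-2-en-1-yl)-6-(trimethylsilyl)phenoxy](tert-butyl)dimethylsilane | COc1cc(OCc2ccccc2)c(CC=C(C)C)c(O[Si](C)(C)C(C)(C)C)c1[Si](C)(C)C | intermediate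
19 | [3-(benzyloxy)-2-{[(2S)-3,3-dimethyloxiran-2-yl]methyl}-5-methoxy-6-(trimethylsilyl)phenoxy](tert-butyl)dimethylsilane | COc1cc(OCc2ccccc2)c(C[C@@H]2OC2(C)C)c(O[Si](C)(C)C(C)(C)C)c1[Si](C)(C)C | intermediate
20 | [3-(benzyloxy)-2-{[(2S)-3,3-dimethyloxiran-2-yl]methyl}-6-iodo-5-methoxyphenoxy](tert-butyl)dimethylsilane | COc1cc(OCc2ccccc2)c(C[C@@H]2OC2(C)C)c(O[Si](C)(C)C(C)(C)C)c1I | intermediate
21 | 3-(benzyloxy)-2-{[(2S)-3,3-dimethyloxiran-2-yl]methyl}-6-iodo-5-methoxyphenol | COc1cc(OCc2ccccc2)c(C[C@@H]2OC2(C)C)c(O)c1I | intermediate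
22 | (3S)-5-(benzyloxy)-8-iodo-7-methoxy-2,2-dimethylchroman-3-ol | COc1cc(OCc3ccccc3)c2c(c1I)OC(C)(C)[C@@H](O)C2 | intermediate
23 | (E)-3-[4-(benzyloxy)phenyl]prop-2-enoic acid | O=C(O)/C=C/c1ccc(OCc2ccccc2)cc1 | starting material
24 | (E)-3-[4-(benzyloxy)phenyl]-1-(imidazol-1-yl)prop-2-en-1-one | O=C(/C=C/c1ccc(OCc2ccccc2)cc1)n1ccnc1 | intermediate
25 | (E)-3-[4-(benzyloxy)phenyl]-N-methoxy-N-methylprop-2-enamide | CON(C)C(=O)/C=C/c1ccc(OCc2ccccc2)cc1 | intermediate
26 | sodium (3S)-5-(benzyloxy)-8-iodo-7-methoxy-2,2-dimethylchroman-3-olate | COc1cc(OCc3ccccc3)c2c(c1I)OC(C)(C)[C@@H](O[Na])C2 | intermediate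
27 | sodium (3S)-5-(benzyloxy)-8-lithio-7-methoxy-2,2-dimethylchroman-3-olate | COc1cc(OCc3ccccc3)c2c(c1[Li])OC(C)(C)[C@@H](O[Na])C2 | intermediate
28 | (E)-1-[(3S)-5-(benzyloxy)-3-hydroxy-7-methoxy-2,2-dimethylchroman-8-yl]-3-[4-(benzyloxy)phenyl]prop-2-en-1-one | COc1cc(OCc3ccccc3)c2c(c1C(=O)/C=C/c1ccc(OCc3ccccc3)cc1)OC(C)(C)[C@@H](O)C2 | intermediate
29 | (E)-1-[(3S)-3,5-dihydroxy-7-methoxy-2,2-dimethylchroman-8-yl]-3-(4-hydroxyphenyl)prop-2-en-1-one | COc1cc(O)c2c(c1C(=O)/C=C/c1ccc(O)cc1)OC(C)(C)[C@@H](O)C2 | target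

Total steps: 11. Longest linear sequence: 9 (steps 2, 3, 4, 5, 6, 7, 8, 10, 11).

Steps most likely to fail

1. **Step 4.**
   - What may go wrong: the ketene–alkyne union may be too slow at the bulky silyl-bearing terminus. Dimerisation of the vinylketene, a 1,5-hydrogen shift from its allylic CH2 or thermal loss of silicon could then take over.
   - Fallback (sets out from 12 and 2, returns at 17): acetylide 2 is protonated with water, not silylated, to give methoxyethyne F1. This is the least hindered and best-tried partner for this benzannulation, and with 12 in toluene at 80 to 110 °C it should give 3-(benzyloxy)-5-methoxy-2-(3-methylbut-2-en-1-yl)phenol F2. The hydroxyl then steers amine-catalysed ortho-bromination (NBS, i-Pr2NH cat., CH2Cl2, low temperature) to its only open ortho carbon, giving 3-(benzyloxy)-6-bromo-5-methoxy-2-(3-methylbut-2-en-1-yl)phenol F3. O-silylation with (Me3Si)2NH gives [3-(benzyloxy)-6-bromo-5-methoxy-2-(3-methylbut-2-en-1-yl)phenoxy]trimethylsilane F4. Bromine–lithium exchange (n-BuLi, THF, −78 °C) then triggers the retro-Brook oxygen-to-carbon silyl shift that leads to 17.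

2. **Step 7.**
   - What may go wrong: the iodonium source may attack the unsubstituted C6 position and not the crowded C8 ipso carbon, or the epoxide may open during halogenation.
   - Fallback (sets out from 19, returns at 22): the order of events is reversed, so that ipso substitution is done on the chroman. There C8 lies between a methoxy group and a tied-back ring oxygen, and no epoxide is present. Buffered fluoride (TBAF, AcOH, THF, 0 °C) gives 3-(benzyloxy)-2-{[(2S)-3,3-dimethyloxiran-2-yl]methyl}-5-methoxy-6-(trimethylsilyl)phenol F5. The mildest workable promoter (PPTS, CH2Cl2, low temperature) closes it 6-endo to (3S)-5-(benzyloxy)-7-methoxy-2,2-dimethyl-8-(trimethylsilyl)chroman-3-ol F6. ICl (1.0 equiv, CH2Cl2, −78 °C) then effects the classical iododesilylation to 22.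

3. **Step 11.**
   - What may go wrong: once boron is complexed to the ketone, chelation-assisted loss of the O7 methyl group or ionisation of the tertiary pyran ether may compete with debenzylation.
   - Fallback (sets out from 22, returns at 29): the benzyl ether is removed before any carbonyl group is present, with BCl3 and C6HMe5 at −78 °C, giving (3S)-8-iodo-7-methoxy-2,2-dimethylchroman-3,5-diol F7. Both hydroxyls are silylated (TBSOTf, 2,6-lutidine) to the bis(tert-butyldimethylsilyl) ether F8. Iodine–lithium exchange (n-BuLi, THF, −78 °C) is followed by addition to (E)-3-[4-(tert-butyldimethylsilyloxy)phenyl]-N-methoxy-N-methylprop-2-enamide F9. F9 is made in one Horner–Wadsworth–Emmons step from commercial 4-(tert-butyldimethylsilyloxy)benzaldehyde and diethyl {2-[methoxy(methyl)amino]-2-oxoethyl}phosphonate (NaH, THF). The addition gives the tris(tert-butyldimethylsilyl) chalcone F10, and buffered fluoride (TBAF, AcOH, THF) releases 29.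

Further compounds
F1 | step 4 | methoxyethyne | COC#C
F2 | step 4 | 3-(benzyloxy)-5-methoxy-2-(3-methylbut-2-en-1-yl)phenol | COc1cc(OCc2ccccc2)c(CC=C(C)C)c(O)c1
F3 | step 4 | 3-(benzyloxy)-6-bromo-5-methoxy-2-(3-methylbut-2-en-1-yl)phenol | COc1cc(OCc2ccccc2)c(CC=C(C)C)c(O)c1Br
F4 | step 4 | [3-(benzyloxy)-6-bromo-5-methoxy-2-(3-methylbut-2-en-1-yl)phenoxy]trimethylsilane | COc1cc(OCc2ccccc2)c(CC=C(C)C)c(O[Si](C)(C)C)c1Br
F5 | step 7 | 3-(benzyloxy)-2-{[(2S)-3,3-dimethyloxiran-2-yl]methyl}-5-methoxy-6-(trimethylsilyl)phenol | COc1cc(OCc2ccccc2)c(C[C@@H]2OC2(C)C)c(O)c1[Si](C)(C)C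
F6 | step 7 | (3S)-5-(benzyloxy)-7-methoxy-2,2-dimethyl-8-(trimethylsilyl)chroman-3-ol | COc1cc(OCc3ccccc3)c2c(c1[Si](C)(C)C)OC(C)(C)[C@@H](O)C2
F7 | step 11 | (3S)-8-iodo-7-methoxy-2,2-dimethylchroman-3,5-diol | COc1cc(O)c2c(c1I)OC(C)(C)[C@@H](O)C2
F8 | step 11 | (3S)-3,5-bis(tert-butyldimethylsilyloxy)-8-iodo-7-methoxy-2,2-dimethylchroman | COc1cc(O[Si](C)(C)C(C)(C)C)c2c(c1I)OC(C)(C)[C@@H](O[Si](C)(C)C(C)(C)C)C2
F9 | step 11 | (E)-3-[4-(tert-butyldimethylsilyloxy)phenyl]-N-methoxy-N-methylprop-2-enamide | CON(C)C(=O)/C=C/c1ccc(O[Si](C)(C)C(C)(C)C)cc1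
F10 | step 11 | (E)-1-[(3S)-3,5-bis(tert-butyldimethylsilyloxy)-7-methoxy-2,2-dimethylchroman-8-yl]-3-[4-(tert-butyldimethylsilyloxy)phenyl]prop-2-en-1-one | COc1cc(O[Si](C)(C)C(C)(C)C)c2c(c1C(=O)/C=C/c1ccc(O[Si](C)(C)C(C)(C)C)cc1)OC(C)(C)[C@@H](O[Si](C)(C)C(C)(C)C)C2
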